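C1(H3)–C2–C3–C4–C5–C6 is the arm. Ring A = C6–C7=C8(C9O2H)–C10(C11H3)–C12–C13. Lactone ring B = C13–O14–C15(=O)–C16(C17H3)–C22. Ring C = C16–C18(=O)–C19(=O)–C20–C21–C22. Ring D (11 atoms) = C2–C6, C13, C22, C21, C20, C23(C24H3), C25.
Enabling feature: C23 of ring D lies β to the C19 ketone of ring C (through C20), and C19 is flanked by the C18 ketone. Ring D is therefore cut last at C23–C25 into a primary C25 radical on the C6 arm and a C20 (E)-ethylidene 1,2-dione that a Lewis acid can chelate.
Further cuts: C20=C23 (acetaldehyde aldol), C19–O, C16–C17 (methylation), C22–H (conjugate hydride), C19–C20/C16–C22/O14–C15 (Michael–Knoevenagel–lactonisation), C21–C22 (vinyl Grignard), C6–C13/C10–C12 (Diels–Alder), C7–C8 (Stille), C3–C4 (copper-catalysed coupling).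
Forward order: arm and diene, ring A, rings C and B together, C25 iodide, ethylidene dione, ring D last, ester cleavage.
Stereochemistry: C2 comes from (S)-3-bromo-2-methylpropan-1-ol. C6, C10 and C13 come from an exo, face-selective Diels–Alder reaction with the methylene dioxolanone made from (S)-lactic acid. C22 and C16 are set by hydride and methyl delivery to the C12 face of ring B, away from the arm. C23 and C20 are set in the tethered radical closure.
Key step: step 25

Remark on the chemistry: the cyclic 1,2-diones are drawn as diketones although 34 and 37 should be largely enolised toward C20. The C19 carbinol of 33 and C20/C23 of 37 are expected as mixtures and are drawn without configuration because the following steps erase them.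

Step 1
Reactants: 1 (S)-3-bromo-2-methylpropan-1-ol
Product: 2 (S)-(3-bromo-2-methylpropoxy)(tert-butyl)diphenylsilane
Conditions: TBDPSCl, imidazole, CH2Cl2, 0 °C → rt
Reagents that add atoms: tert-butyl(chloro)diphenylsilane, CC(C)(C)[Si](Cl)(c1ccccc1)c1ccccc1
Why: Routine silylation of a primary alcohol leaves the C2 stereocentre untouched, and the TBDPS ether is chosen because it has to outlast Grignard, Lewis acid, borohydride and carbonate steps up to step 19.

Step 2
Reactants: 2 (S)-(3-bromo-2-methylpropoxy)(tert-butyl)diphenylsilane; 3 (4-bromobut-1-yn-1-yl)trimethylsilane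
Product: 5 (R)-tert-butyl{[2-methyl-7-(trimethylsilyl)hept-6-yn-1-yl]oxy}diphenylsilane, via butynylmagnesium bromide 4 (not isolated)
Conditions: 3, Mg, THF, rt; then 2, Li2CuCl4 (5 mol %), NMP, THF, 0 °C → rt
Reagents that add atoms: none
Why: Copper-catalysed cross-coupling of a primary alkyl bromide with a primary alkyl Grignard reagent forms C3–C4 at a carbon that is not stereogenic, so C2 is carried over unchanged while the silyl cap masks the acidic alkyne terminus.

Step 3
Reactants: 5 silyl-capped alkyne
Product: 6 (R)-tert-butyl[(2-methylhept-6-yn-1-yl)oxy]diphenylsilane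
Conditions: K2CO3 (0.2 equiv), MeOH, rt
Reagents that add atoms: none
Why: Methoxide-induced protodesilylation cleaves only the C(sp)–Si bond, the hindered TBDPS ether being stable to these conditions.

Step 4
Reactants: 6 terminal alkyne
Product: 8 (R,E)-tert-butyl[(7-iodo-2-methylhept-6-en-1-yl)oxy]diphenylsilane, via alkenylzirconocene chloride 7 (not isolated)
Conditions: Cp2ZrHCl, THF, rt; then I2, THF, 0 °C
Reagents that add atoms: iodine, II
Why: syn-Hydrozirconation places zirconium on the terminal carbon C7 and iodinolysis proceeds with retention, which gives the E-alkenyl iodide needed for an outside arm in the later diene.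

Step 5
Reactants: 9 propyne
Product: 11 tert-butyl but-2-ynoate, via prop-1-ynyllithium 10 (not isolated)
Conditions: n-BuLi, THF, −78 °C; then Boc2O, −78 → 0 °C
Reagents that add atoms: di-tert-butyl dicarbonate, CC(C)(C)OC(=O)OC(=O)OC(C)(C)C
Why: Acylation of a lithium acetylide by the dicarbonate brings in C9 directly as the acid-labile tert-butyl ester that is removed in the last step.

Step 6
Reactants: 11 tert-butyl but-2-ynoate
Product: 12 tert-butyl (E)-2-(tributylstannyl)but-2-enoate
Conditions: Bu3SnH, Pd(PPh3)4 (2 mol %), THF, 0 °C → rt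
Reagents that add atoms: tributyltin hydride, CCCC[SnH](CCCC)CCCC
Why: Palladium-catalysed hydrostannation of an alkynoate is a syn addition that puts tin on the α-carbon C8, so the C11 methyl ends cis to the ester, the less stable geometry that a condensation route would not deliver.

Step 7
Reactants: 8 E-alkenyl iodide; 12 α-stannyl enoate
Product: 13 tert-butyl (2Z,3E,8R)-9-[(tert-butyldiphenylsilyl)oxy]-2-ethylidene-8-methylnon-3-enoate
Conditions: Pd(PPh3)4 (5 mol %), CuI (20 mol %), CsF, DMF, 45 °C
Reagents that add atoms: none
Why: Stille coupling with copper and fluoride co-promotion, established for α-stannyl enoates, joins C7 to C8 with retention at both alkenes and gives a diene whose arm and methyl group both take outside positions in the s-cis form.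

Step 8
Reactants: 14 (S)-lactic acid; 15 pivalaldehyde
Product: 16 (2S,5S)-2-tert-butyl-5-methyl-1,3-dioxolan-4-one
Conditions: p-TsOH (cat.), pentane, reflux, Dean–Stark trap; crystallisation from cold pentane
Reagents that add atoms: none
Why: Acid-catalysed acetalisation under equilibrating conditions favours the cis-2,5-disubstituted dioxolanone, so the lactic acid stereocentre is copied onto the acetal carbon and crystallisation removes the trans isomer.

Step 9
Reactants: 16 cis-dioxolanone
Product: 18 (S)-2-tert-butyl-5-methylene-1,3-dioxolan-4-one, via bromodioxolanone 17 (not isolated)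
Conditions: NBS, AIBN (cat.), PhCF3, reflux; then Et3N, Et2O, 0 °C → rt
Reagents that add atoms: none
Why: Wohl–Ziegler bromination at the captodative C–H next to carbonyl and oxygen, followed by E2 loss of HBr toward the methyl group, gives the exocyclic alkene C12=C13 and leaves the acetal carbon as the only, configurationally stable, stereocentre.

Step 10
Reactants: 13 diene; 18 (S)-methylene dioxolanone
Product: 19 ring A spiro-dioxolanone cycloadduct
Conditions: 18 (3 equiv), BHT (cat.), toluene, 110 °C, sealed tube
Reagents that add atoms: none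
Why: In this thermal Diels–Alder reaction, of a type established for α-oxygenated methylene lactones, the C8 ester directs the new quaternary carbon para (C13 to C6, C12 to C10), the dienophile carbonyl reacts exo so that O14 ends cis to the two outside diene substituents (arm on C6, C11 methyl on C10), and approach opposite the tert-butyl group fixes the absolute configuration of C6, C10 and C13.

Step 11
Reactants: 19 cycloadduct
Product: 20 α-hydroxy N-methoxy-N-methylamide (C13–OH, C22 amide)
Conditions: MeNH(OMe)·HCl, i-PrMgCl, THF, −20 → 0 °C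
Reagents that add atoms: N,O-dimethylhydroxylamine hydrochloride, CNOC.Cl
Why: Aminolysis of the activated acylal-type lactone by the magnesium amide releases the auxiliary as pivalaldehyde and unveils the tertiary O14–H, the hindered tert-butyl enoate being inert.

Step 12
Reactants: 20 amide
Product: 21 α-hydroxy vinyl ketone (C13(OH)–C22(=O)–C21H=C20H2)
Conditions: CH2=CHMgBr (3.5 equiv), THF, −20 → 0 °C; inverse quench into cold 1 M HCl
Reagents that add atoms: vinylmagnesium bromide, C=C[Mg]Br
Why: Ketone synthesis from an N-methoxy-N-methylamide stops at the chelated tetrahedral intermediate, and the inverse acidic quench keeps the liberated amine from adding to the new enone.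

Step 13
Reactants: 22 methyl acetoacetate
Product: 23 methyl 3-(trimethylsilyloxy)but-2-enoate
Conditions: TMSCl, Et3N, hexane, rt
Reagents that add atoms: chlorotrimethylsilane, C[Si](C)(C)Cl
Why: O-Silylation of the readily enolised β-keto ester is a standard enol silane preparation.

Step 14
Reactants: 23 mono(silyl) enol ether
Product: 25 1-methoxy-1,3-bis(trimethylsilyloxy)buta-1,3-diene, via lithium dienolate 24 (not isolated)
Conditions: LDA, THF, −78 °C; then TMSCl, −78 → 0 °C
Reagents that add atoms: chlorotrimethylsilane, C[Si](C)(C)Cl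
Why: γ-Deprotonation of the silyloxy crotonate and O-silylation of the dienolate give the neutral equivalent of the acetoacetate dianion, nucleophilic at its terminal carbon C19.

Step 15
Reactants: 21 vinyl ketone; 25 bis(silyloxy)diene
Product: 26 methyl 3,7-dioxoheptanoate attached through C22 to C13
Conditions: Sc(OTf)3 (10 mol %), CH2Cl2, −78 → −40 °C; then 0.5 M HCl, THF, 0 °C
Reagents that add atoms: none
Why: In this Mukaiyama–Michael addition the dienol ether attacks through C19 the unsubstituted β-carbon C20 of the Lewis-acid-activated vinyl ketone, and the acidic work-up frees both carbonyl groups and any silylated O14.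

Step 16
Reactants: 26 dioxo ester
Product: 27 tricyclic acyl butenolide (C16=C22, C18=O)
Conditions: piperidine (20 mol %), AcOH (20 mol %), 4 Å molecular sieves, toluene, 80 °C
Reagents that add atoms: none
Why: Intramolecular Knoevenagel condensation of the C16 methylene with the C22 ketone closes the only possible six-membered ring, as in the aldol stage of a Robinson annulation next to a quaternary carbon, and lactonisation of O14–H onto C15 with E1cB loss of water completes rings C and B without creating a stereocentre.

Step 17
Reactants: 27 acyl butenolide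
Product: 28 cis-fused β-keto lactone
Conditions: NaBH4, THF–MeOH, −40 °C; aq NH4Cl
Reagents that add atoms: none
Why: 1,4-Reduction of an alkylidene 1,3-dicarbonyl unit, far more electrophilic than the C7=C8 enoate, stops at a stabilised enolate that shields C18; because C21 lies in the lactone plane, C22 must sit equatorial on ring A, which puts C5 of the arm directly over the C6 face of ring B, so hydride should enter from the C12 face and set C22, with C16 settling cis-fused on protonation.

Step 18
Reactants: 28 β-keto lactone
Product: 29 C16-methyl β-keto lactone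
Conditions: MeI, K2CO3, acetone, rt
Reagents that add atoms: iodomethane, CI
Why: C-Alkylation of the β-keto lactone enolate brings the methyl group in from the C12 face, the only one that keeps the bicycle cis-fused and avoids the arm, and so creates the quaternary C16 syn to H22.

Step 19
Reactants: 29 silyl ether
Product: 30 primary C25 alcohol
Conditions: HF·pyridine, pyridine, THF, 0 °C → rt
Reagents that add atoms: none
Why: Fluoride cleavage of the silyl ether in a buffered acidic medium is preferred to basic fluoride sources because the non-enolisable β-keto lactone is open to retro-Claisen cleavage by nucleophilic base.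

Step 20
Reactants: 30 alcohol
Product: 31 primary C25 iodide
Conditions: I2, PPh3, imidazole, CH2Cl2, 0 °C
Reagents that add atoms: iodine, II
Why: Appel-type iodination of the only hydroxy group runs through an alkoxyphosphonium salt and SN2 attack of iodide at C25, and it is placed before the phosphine-sensitive dione and enone exist.

Step 21
Reactants: 31 iodo ketone
Product: 33 C19 ketol, via potassium enolate 32 (not isolated)
Conditions: KHMDS (1.05 equiv), THF, −78 °C; then 2-(phenylsulfonyl)-3-phenyloxaziridine, −78 °C; AcOH
Reagents that add atoms: 2-(phenylsulfonyl)-3-phenyloxaziridine, O=S(=O)(N1OC1c1ccccc1)c1ccccc1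
Why: Enolate hydroxylation with an N-sulfonyloxaziridine can occur only at C19, the sole enolisable carbon, while the β-branched primary iodide is not attacked at this temperature and the configuration of the new carbinol is irrelevant.

Step 22
Reactants: 33 ketol
Product: 34 ring C 1,2-dione
Conditions: Dess–Martin periodinane, CH2Cl2, 0 °C → rt
Reagents that add atoms: none
Why: Periodinane oxidation converts the α-ketol into the 1,2-dione under neutral conditions that an alkyl iodide, a lactone and a tert-butyl ester tolerate.

Step 23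
Reactants: 34 dione; 35 acetaldehyde
Product: 37 C20 aldol adduct, via trimethylsilyl enol ether 36 (not isolated)
Conditions: TMSCl, Et3N, CH2Cl2, 0 °C; evaporation and pentane filtration; then CH3CHO, BF3·OEt2, CH2Cl2, −78 °C
Reagents that add atoms: none
Why: In this Mukaiyama aldol addition O-silylation fixes the only possible enol (toward C20) and loss of the silyl group makes the attack on activated acetaldehyde irreversible, which a stabilised free dione enolate would not ensure, and the new centres are erased in the next step.

Step 24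
Reactants: 37 aldol adduct
Product: 38 (E)-ethylidene dione with C25 iodide arm
Conditions: CSA (5 mol %), 4 Å molecular sieves, CH2Cl2, 0 °C → rt
Reagents that add atoms: none
Why: Acid-catalysed dehydration through enol-assisted ionisation of the C23 hydroxy group gives the more stable E isomer (C24 turned away from the C19 oxygen), and base is avoided so that C24 is not deprotonated toward the vinyl enol tautomer.

Step 25
Reactants: 38 iodo ethylidene dione
Product: 39 tert-butyl ester of the target (ring D closed)
Conditions: (Me3Si)3SiH (1.5 equiv, syringe pump over 10 h), Et3B (0.3 equiv in portions), air, Yb(OTf)3 (1.1 equiv), CH2Cl2–THF 4:1, 2 mM, 0 °C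
Reagents that add atoms: none
Why: Ethyl radicals from Et3B and air start a chain in which the silyl radical abstracts iodine from C25, the nucleophilic primary radical adds to C23 of the ytterbium-chelated ene-dione, and the C20 radical (delocalised onto the C19 oxygen) takes hydrogen from the silane. The closest known reaction type is the endo-selective reductive macrocyclisation of ω-iodoalkyl enones (an intramolecular Giese addition), combined with the Lewis acid acceleration known for β-substituted chelating acceptors. Ring D closes in the 11-endo-trig mode, the 10-exo alternative at C20 running against the polarity of the acceptor. C23 is controlled by the tether and the alkene geometry: the arm is anchored at C6 on the face of ring C that carries C13, so C25 can reach only that face of the planar s-cis enone, and with C24 syn to C21 this attack gives the required configuration. C20 receives hydrogen on the face opposite the new bridge, and because it is enolisable any epimer should drain to the same less strained isomer. The step needs cyclisation to outrun hydrogen transfer to the C25 radical and silyl attack on the dione, which is addressed by high dilution, slow addition of a modest hydrogen donor, fast iodine abstraction, and the lowered acceptor LUMO that chelation of the adjacent C18 and C19 carbonyls provides against the retarding β-methyl group.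

Step 26
Reactants: 39 tert-butyl ester
Product: 40 CNP0115928.1
Conditions: TFA–CH2Cl2 1:4, 0 °C → rt
Reagents that add atoms: none
Why: Acidolysis of the tert-butyl ester by loss of isobutene leaves lactone, dione and enoic acid intact, and the acidic medium lets C20 equilibrate through its enol should any epimer have survived.

Compound list
1 | (S)-3-bromo-2-methylpropan-1-ol | OC[C@H](C)CBr | starting material
2 | (S)-(3-bromo-2-methylpropoxy)(tert-butyl)diphenylsilane | CC(C)(C)[Si](c1ccccc1)(c1ccccc1)OC[C@H](C)CBr | intermediate
3 | (4-bromobut-1-yn-1-yl)trimethylsilane | C[Si](C)(C)C#CCCBr | starting material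
4 | [4-(trimethylsilyl)but-3-yn-1-yl]magnesium bromide | C[Si](C)(C)C#CCC[Mg]Br | intermediate
5 | (R)-tert-butyl{[2-methyl-7-(trimethylsilyl)hept-6-yn-1-yl]oxy}diphenylsilane | CC(C)(C)[Si](c1ccccc1)(c1ccccc1)OC[C@H](C)CCCC#C[Si](C)(C)C | intermediate
6 | (R)-tert-butyl[(2-methylhept-6-yn-1-yl)oxy]diphenylsilane | CC(C)(C)[Si](c1ccccc1)(c1ccccc1)OC[C@H](C)CCCC#C | intermediate
7 | (E)-alkenylzirconocene chloride from 6 (Zr on C7, cyclopentadienyl ligands drawn σ-bound) | CC(C)(C)[Si](c1ccccc1)(c1ccccc1)OC[C@H](C)CCC/C=C/[Zr](Cl)(C1C=CC=C1)C1C=CC=C1 | intermediate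
8 | (R,E)-tert-butyl[(7-iodo-2-methylhept-6-en-1-yl)oxy]diphenylsilane | CC(C)(C)[Si](c1ccccc1)(c1ccccc1)OC[C@H](C)CCC/C=C/I | intermediate
9 | propyne | CC#C | starting material
10 | prop-1-ynyllithium | CC#C[Li] | intermediate
11 | tert-butyl but-2-ynoate | CC#CC(=O)OC(C)(C)C | intermediate
12 | tert-butyl (E)-2-(tributylstannyl)but-2-enoate (methyl cis to ester) | C/C=C(/[Sn](CCCC)(CCCC)CCCC)C(=O)OC(C)(C)C | intermediate
13 | tert-butyl (2Z,3E,8R)-9-[(tert-butyldiphenylsilyl)oxy]-2-ethylidene-8-methylnon-3-enoate | CC(C)(C)[Si](c1ccccc1)(c1ccccc1)OC[C@H](C)CCC/C=C/C(=C/C)C(=O)OC(C)(C)C | intermediate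
14 | (S)-lactic acid | C[C@H](O)C(=O)O | starting material
15 | pivalaldehyde | CC(C)(C)C=O | starting material
16 | (2S,5S)-2-tert-butyl-5-methyl-1,3-dioxolan-4-one (cis) | C[C@@H]1O[C@H](C(C)(C)C)OC1=O | intermediate
17 | (2R,5R)-5-bromo-2-tert-butyl-5-methyl-1,3-dioxolan-4-one (Br trans to tert-butyl) | C[C@]1(Br)O[C@H](C(C)(C)C)OC1=O | intermediate
18 | (S)-2-tert-butyl-5-methylene-1,3-dioxolan-4-one | C=C1O[C@H](C(C)(C)C)OC1=O | intermediate
19 | (6S,10S,13R) cycloadduct: ring A cyclohexene (C7=C8–CO2tBu) with the (R)-5-(TBDPS-oxy)-4-methylpentyl arm on C6 and methyl on C10, spiro at C13 to (S)-2-tert-butyl-1,3-dioxolan-4-one; arm, C11 methyl and O14 mutually cis, tert-butyl trans to C6 | CC(C)(C)[Si](c1ccccc1)(c1ccccc1)OC[C@H](C)CCC[C@H]1C=C(C(=O)OC(C)(C)C)[C@@H](C)C[C@@]12O[C@H](C(C)(C)C)OC2=O | intermediate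
20 | ring A α-hydroxy N-methoxy-N-methylamide: C13 carries OH (cis to arm and C11 methyl) and C22(=O)N(OMe)Me; C2, C6, C10, C13 as in 19 | CC(C)(C)[Si](c1ccccc1)(c1ccccc1)OC[C@H](C)CCC[C@H]1C=C(C(=O)OC(C)(C)C)[C@@H](C)C[C@]1(O)C(=O)N(C)OC | intermediate
21 | ring A α-hydroxy vinyl ketone, C13(OH)–C22(=O)–CH=CH2; stereocentres as in 19 | CC(C)(C)[Si](c1ccccc1)(c1ccccc1)OC[C@H](C)CCC[C@H]1C=C(C(=O)OC(C)(C)C)[C@@H](C)C[C@]1(O)C(=O)C=C | intermediate
22 | methyl acetoacetate | COC(=O)CC(C)=O | starting material
23 | methyl 3-(trimethylsilyloxy)but-2-enoate | COC(=O)C=C(C)O[Si](C)(C)C | intermediate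
24 | lithium dienolate of 23 | COC(O[Li])=CC(=C)O[Si](C)(C)C | intermediate
25 | 1-methoxy-1,3-bis(trimethylsilyloxy)buta-1,3-diene | COC(O[Si](C)(C)C)=CC(=C)O[Si](C)(C)C | intermediate
26 | methyl 3,7-dioxoheptanoate whose C7 (= C22) is bound to C13(OH) of ring A; stereocentres as in 19 | CC(C)(C)[Si](c1ccccc1)(c1ccccc1)OC[C@H](C)CCC[C@H]1C=C(C(=O)OC(C)(C)C)[C@@H](C)C[C@]1(O)C(=O)CCCC(=O)CC(=O)OC | intermediate
27 | tricyclic acyl butenolide: ring B lactone with C16=C22 fused to the ring C cyclohexenone (C18=O), spiro at C13 to ring A; stereocentres as in 19 | CC(C)(C)[Si](c1ccccc1)(c1ccccc1)OC[C@H](C)CCC[C@H]1C=C(C(=O)OC(C)(C)C)[C@@H](C)C[C@@]12OC(=O)C3=C2CCCC3=O | intermediate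
28 | cis-fused β-keto lactone: H16 and H22 both on the C12 face of ring B, ring C syn to C6 | CC(C)(C)[Si](c1ccccc1)(c1ccccc1)OC[C@H](C)CCC[C@H]1C=C(C(=O)OC(C)(C)C)[C@@H](C)C[C@@]12OC(=O)[C@H]3C(=O)CCC[C@@H]23 | intermediate
29 | C16-methyl β-keto lactone (C17 methyl syn to H22), TBDPS ether | CC(C)(C)[Si](c1ccccc1)(c1ccccc1)OC[C@H](C)CCC[C@H]1C=C(C(=O)OC(C)(C)C)[C@@H](C)C[C@@]12OC(=O)[C@@]3(C)C(=O)CCC[C@@H]23 | intermediate
30 | C25 primary alcohol of the tricycle | OC[C@H](C)CCC[C@H]1C=C(C(=O)OC(C)(C)C)[C@@H](C)C[C@@]12OC(=O)[C@@]3(C)C(=O)CCC[C@@H]23 | intermediate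
31 | C25 primary iodide of the tricycle, (R)-5-iodo-4-methylpentyl arm | IC[C@H](C)CCC[C@H]1C=C(C(=O)OC(C)(C)C)[C@@H](C)C[C@@]12OC(=O)[C@@]3(C)C(=O)CCC[C@@H]23 | intermediate
32 | potassium C18=C19 enolate of 31 | IC[C@H](C)CCC[C@H]1C=C(C(=O)OC(C)(C)C)[C@@H](C)C[C@@]12OC(=O)[C@@]3(C)C(O[K])=CCC[C@@H]23 | intermediate
33 | C19-hydroxy C18-ketone (C19 epimers) | IC[C@H](C)CCC[C@H]1C=C(C(=O)OC(C)(C)C)[C@@H](C)C[C@@]12OC(=O)[C@@]3(C)C(=O)C(O)CC[C@@H]23 | intermediate
34 | C18,C19-dione (enolises toward C20) | IC[C@H](C)CCC[C@H]1C=C(C(=O)OC(C)(C)C)[C@@H](C)C[C@@]12OC(=O)[C@@]3(C)C(=O)C(=O)CC[C@@H]23 | intermediate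
35 | acetaldehyde | CC=O | starting material
36 | C19 O-trimethylsilyl enol ether (C19=C20) of 34 | IC[C@H](C)CCC[C@H]1C=C(C(=O)OC(C)(C)C)[C@@H](C)C[C@@]12OC(=O)[C@@]3(C)C(=O)C(O[Si](C)(C)C)=CC[C@@H]23 | intermediate
37 | C20 (1-hydroxyethyl) dione (mixture at C20 and C23) | IC[C@H](C)CCC[C@H]1C=C(C(=O)OC(C)(C)C)[C@@H](C)C[C@@]12OC(=O)[C@@]3(C)C(=O)C(=O)C(C(C)O)C[C@@H]23 | intermediate
38 | tricyclic C20 (E)-ethylidene C18,C19-dione with the (R)-5-iodo-4-methylpentyl arm on C6, tert-butyl ester | IC[C@H](C)CCC[C@H]1C=C(C(=O)OC(C)(C)C)[C@@H](C)C[C@@]12OC(=O)[C@@]3(C)C(=O)C(=O)/C(=C/C)C[C@@H]23 | intermediate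
39 | tert-butyl ester of the target, (2R,6S,10S,13R,16R,20R,22R,23R) | C[C@@H]1CCC[C@H]2C=C(C(=O)OC(C)(C)C)[C@@H](C)C[C@@]23OC(=O)[C@@]2(C)C(=O)C(=O)[C@H](C[C@H]23)[C@H](C)C1 | intermediate
40 | CNP0115928.1, (2R,6S,10S,13R,16R,20R,22R,23R) | C[C@@H]1CCC[C@H]2C=C(C(=O)O)[C@@H](C)C[C@@]23OC(=O)[C@@]2(C)C(=O)C(=O)[C@H](C[C@H]23)[C@H](C)C1 | target

Total step count: 26
Longest linear sequence: 20 steps (1–4, 7, 10–12, 15–26)

Steps most likely to fail

1. Step 25.
- What may go wrong: hydrogen transfer from the silane to the C25 radical before the slow closure of an 11-membered ring onto a β-methyl-substituted carbon, and addition of silyl or ethyl radicals to the ene-dione.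
- Fallback (polar instead of radical closure of the same bond): the sequence sets out from 38. AgNO2 in Et2O replaces iodide by nitro (Victor Meyer reaction) to give the nitroalkane F1. A catalytic amount of a hindered amine base at high dilution then closes C23–C25 by a reversible intramolecular nitro-Michael addition, giving the C25-nitro macrocycle F2 under thermodynamic control. Radical denitration with Bu3SnH and AIBN in hot toluene removes the nitro group and rejoins the route at 39.

2. Step 23.
- What may go wrong: low nucleophilicity at C20 of an enol silane that carries the C18 acyl group, self-condensation of acetaldehyde, and retro-aldol cleavage on work-up.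
- Fallback (alkylation–elimination instead of aldol–dehydration): the sequence sets out from enol silane 36. 1-Chloroethyl phenyl sulfide and ZnBr2 generate a thionium ion that alkylates C20 irreversibly to give the β-phenylthio dione F3. mCPBA at −78 °C gives the sulfoxide F4, sulfur being oxidised much faster than the alkyl iodide. Gentle heating in toluene over CaCO3 brings about syn elimination toward the acidic C20–H, which arrives at 38 without acid or base.

3. Step 15.
- What may go wrong: polymerisation of vinyl ketone 21 under Lewis acid, bonding through the central carbon of diene 25, or a competing [4+2] cycloaddition.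
- Fallback (ring C built as a plain cyclohexenone, C15 brought in as carbon monoxide): the sequence sets out from amide 20. Pent-4-enylmagnesium bromide gives the pentenyl ketone F5. Tsuji–Wacker oxidation (PdCl2, CuCl, O2, DMF–H2O) of the terminal alkene gives the 1,5-diketone F6. Base-mediated aldol condensation, in which only the C16 methyl can reach C22 through a six-membered ring, gives the 3-substituted cyclohexenone F7. α-Iodination (I2, pyridine) gives the iodoenone F8. Carbonylative lactonisation (PdCl2(PPh3)2, CO, Et3N, THF) with the tertiary O14–H closes ring B and rejoins the route at 27.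

Further compounds
F1 | step 25 | C25 nitroalkane analogue of 38 | [O-][N+](=O)C[C@H](C)CCC[C@H]1C=C(C(=O)OC(C)(C)C)[C@@H](C)C[C@@]12OC(=O)[C@@]3(C)C(=O)C(=O)/C(=C/C)C[C@@H]23
F2 | step 25 | C25-nitro derivative of macrocycle 39 (C25 undefined) | C[C@@H]1CCC[C@H]2C=C(C(=O)OC(C)(C)C)[C@@H](C)C[C@@]23OC(=O)[C@@]2(C)C(=O)C(=O)[C@H](C[C@H]23)[C@H](C)C1[N+](=O)[O-]
F3 | step 23 | C20 [1-(phenylthio)ethyl] dione (mixture at C20 and C23) | IC[C@H](C)CCC[C@H]1C=C(C(=O)OC(C)(C)C)[C@@H](C)C[C@@]12OC(=O)[C@@]3(C)C(=O)C(=O)C(C(C)Sc4ccccc4)C[C@@H]23
F4 | step 23 | C20 [1-(phenylsulfinyl)ethyl] dione (mixture at C20, C23 and S) | IC[C@H](C)CCC[C@H]1C=C(C(=O)OC(C)(C)C)[C@@H](C)C[C@@]12OC(=O)[C@@]3(C)C(=O)C(=O)C(C(C)S(=O)c4ccccc4)C[C@@H]23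
F5 | step 15 | ring A α-hydroxy pent-4-enyl ketone | CC(C)(C)[Si](c1ccccc1)(c1ccccc1)OC[C@H](C)CCC[C@H]1C=C(C(=O)OC(C)(C)C)[C@@H](C)C[C@]1(O)C(=O)CCCC=C
F6 | step 15 | ring A α-hydroxy 1,5-diketone (C22 and C18 ketones) | CC(C)(C)[Si](c1ccccc1)(c1ccccc1)OC[C@H](C)CCC[C@H]1C=C(C(=O)OC(C)(C)C)[C@@H](C)C[C@]1(O)C(=O)CCCC(C)=O
F7 | step 15 | 3-substituted cyclohex-2-enone (C16H=C22, C18=O) on C13(OH) | CC(C)(C)[Si](c1ccccc1)(c1ccccc1)OC[C@H](C)CCC[C@H]1C=C(C(=O)OC(C)(C)C)[C@@H](C)C[C@]1(O)C2=CC(=O)CCC2
F8 | step 15 | 2-iodo derivative of F7 (iodine on C16) | CC(C)(C)[Si](c1ccccc1)(c1ccccc1)OC[C@H](C)CCC[C@H]1C=C(C(=O)OC(C)(C)C)[C@@H](C)C[C@]1(O)C2=C(I)C(=O)CCC2
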